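**Retrosynthetic overview**
1. Structural basis: in ring B, C10 and C8 each carry one carbon (C20 and C17) and flank C9, which carries the C11–C16 chain. With oxygen at C7 this is the pattern of 2,6-dimethyl-1,4-benzoquinone, whose C5=C10 bond serves as dienophile.
2. Ring B is the quinone; ring A is closed onto it (C1–C10 and C4–C5) by a catalyst-controlled Diels–Alder reaction with 4-methylpenta-1,3-diene, then C5 is epimerised to the trans-decalin.
3. C9–C11 is made by 1,2-addition of a C11–C15 alkylcerium (C13 from methyl (R)-3-methylglutarate) to the C9 ketone of the 7-en-9-one; oxidative 1,3-transposition then moves the oxygen to C7.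
4. End game: 7-oxo-8-ene → 9α-H and Δ7 (reductive enol triflation, formate reduction) → 7α,8α-epoxide → 7α-hydroxy-8(17)-ene → acetate; the C15 silyl ether becomes the methyl ester last.

Key step: step 1

**Remarks and assumptions**
- Labdane numbering is used for all ring atoms (ring A: C1–C5, C10; ring B: C5–C10). Quinone C4, C5, C6, C1, C2, C3 become C6, C5, C10, C9, C8, C7.
- Assumption: the catalyst antipode follows from the usual binding model of oxazaborolidinium–quinone complexes (boron on the C6 carbonyl lone pair syn to H-5, diene on the face away from the ring phenyl), which points to the (R)-catalyst. Were the adduct antipodal, the (S)-catalyst would be used with no other change.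
- Assumption: methyl (R)-3-methylglutarate is bought as a single enantiomer.
- The C8 centre in compounds 5–8 and the C9 carbinol centre in 17 are erased later; their configuration is of no consequence.

**Step 1**
Reactants: 1 2,6-dimethyl-1,4-benzoquinone; 2 4-methylpenta-1,3-diene
Product: 4 trans-fused enedione (4aS,8aS)-2,5,5,8a-tetramethyl-4a,5,8,8a-tetrahydronaphthalene-1,4-dione, via cis-fused cycloadduct 3 (not isolated)
Conditions: (R)-1-(2-methylphenyl)-3,3-diphenyltetrahydro-1H,3H-pyrrolo[1,2-c][1,3,2]oxazaborole (20 mol %), (CF3SO2)2NH (18 mol %), 2 (5 equiv), CH2Cl2, −78 → −20 °C; then Et3N; basic Al2O3 (Brockmann grade 1), CH2Cl2, rt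
Reagents that add atoms: none
Why: The cationic oxazaborolidinium binds the C6 carbonyl of 1 (the one flanked by two CH groups) and activates C5=C10 for an asynchronous, concerted normal-demand [4+2] cycloaddition; the closest known type is the chiral-Lewis-acid Diels–Alder reaction of dialkylbenzoquinones. The unsubstituted diene terminus (largest HOMO coefficient) bonds to the methyl-bearing β-carbon C10 and the CMe2 terminus to C5, so ring A closes as a six-membered ring by suprafacial addition and the cis adduct 3 results. C10 is set by the catalyst, whose ring phenyl covers one face of the bound C5=C10 bond; C5 is set afterwards by equilibration on alumina, because H-5 is α to the C6 carbonyl and the fusion should relax through the enol to the trans isomer 4. The step needs orientation and face selectivity: the site of boron coordination and the diene polarisation give the first, the catalyst antipode the second; endo/exo does not matter because neither diene terminus carries a further stereocentre. The diene reaches its s-cis form only against the strain of its Z-methyl group, so an excess and a long reaction time are planned.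

**Step 2**
Reactants: 4 trans-fused enedione
Product: 5 (4aS,8aS)-2,5,5,8a-tetramethyloctahydronaphthalene-1,4-dione (trans-fused; C2 epimers)
Conditions: H2 (1–3 atm), Pd/C (10 wt %), EtOAc, rt
Reagents that add atoms: none
Why: Heterogeneous catalytic hydrogenation should saturate both the electron-poor C7=C8 bond and the ring A C2=C3 bond; the ketones and the C5 and C10 centres are untouched, and the quaternary C10 rules out aromatisation.

**Step 3**
Reactants: 5 saturated trans-dione
Product: 7 enol triflate (4aS,8aS)-3,4a,8,8-tetramethyl-4-oxo-3,4,4a,5,6,7,8,8a-octahydronaphthalen-1-yl trifluoromethanesulfonate (C3 epimers), via C6 lithium enolate 6 (not isolated)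
Conditions: LiN(SiMe3)2 (1.05 equiv), THF, −78 °C; then N-(5-chloropyridin-2-yl)bis(trifluoromethanesulfonyl)imide, −78 → 0 °C
Reagents that add atoms: N-(5-chloropyridin-2-yl)bis(trifluoromethanesulfonyl)imide, FC(F)(F)S(=O)(=O)N(c1ccc(Cl)cn1)S(=O)(=O)C(F)(F)F
Why: Kinetic deprotonation should occur at C7, the only methylene α to a carbonyl (H-5 and H-8 are hindered methines), and O-sulfonylation of the C6 enolate gives the enol triflate (kinetic enolate trapping) without touching C5.

**Step 4**
Reactants: 7 enol triflate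
Product: 9 (4aS,8aS)-2,5,5,8a-tetramethyl-4a,5,6,7,8,8a-hexahydronaphthalen-1(4H)-one, via deconjugated enone 8 (not isolated)
Conditions: Pd(OAc)2 (5 mol %), PPh3 (10 mol %), HCO2H, n-Bu3N, DMF, 60 °C; then DBU, CH2Cl2, rt
Reagents that add atoms: none
Why: Oxidative addition of the vinyl triflate to zerovalent palladium, formate-to-hydride exchange and reductive elimination (palladium-catalysed formate reduction) remove the C6 oxygen and leave C6=C7; DBU then moves the double bond through the C9 dienolate into conjugation as the more stable trisubstituted 7-en-9-one.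

**Step 5**
Reactants: 10 methyl (R)-3-methylglutarate [(3R)-5-methoxy-3-methyl-5-oxopentanoic acid]
Product: 11 methyl (3R)-5-hydroxy-3-methylpentanoate
Conditions: BH3·SMe2, THF, 0 °C → rt; MeOH quench
Reagents that add atoms: none
Why: Borane reduces the carboxylic acid through its acyloxyborane far faster than the ester (chemoselective borane reduction); the C13 centre is not involved.

**Step 6**
Reactants: 11 methyl (3R)-5-hydroxy-3-methylpentanoate
Product: 12 methyl (3R)-5-[(tert-butyldimethylsilyl)oxy]-3-methylpentanoate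
Conditions: t-BuMe2SiCl, imidazole, DMF, rt
Reagents that add atoms: tert-butyldimethylsilyl chloride, CC(C)(C)[Si](C)(C)Cl
Why: Imidazole-promoted silylation of the primary alcohol masks the future C15 oxygen and prevents lactonisation.

**Step 7**
Reactants: 12 silyl ether ester
Product: 13 (3S)-5-[(tert-butyldimethylsilyl)oxy]-3-methylpentan-1-ol
Conditions: LiAlH4, THF, 0 °C
Reagents that add atoms: none
Why: Hydride reduction of the ester gives the primary alcohol that becomes C11; the silyl ether is stable to LiAlH4 at 0 °C.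

**Step 8**
Reactants: 13 (3S)-5-[(tert-butyldimethylsilyl)oxy]-3-methylpentan-1-ol
Product: 14 tert-butyl{[(3R)-5-iodo-3-methylpentyl]oxy}dimethylsilane
Conditions: I2, PPh3, imidazole, CH2Cl2, 0 °C → rt
Reagents that add atoms: iodine, II
Why: Appel-type iodination of the primary alcohol proceeds through the alkoxyphosphonium iodide and leaves the silyl ether and the remote stereocentre untouched.

**Step 9**
Reactants: 14 tert-butyl{[(3R)-5-iodo-3-methylpentyl]oxy}dimethylsilane; 9 (4aS,8aS)-2,5,5,8a-tetramethyl-4a,5,6,7,8,8a-hexahydronaphthalen-1(4H)-one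
Product: 17 tertiary allylic alcohol (1S,4aS,8aS)-1-[(3S)-5-{[tert-butyl(dimethyl)silyl]oxy}-3-methylpentyl]-2,5,5,8a-tetramethyl-1,4,4a,5,6,7,8,8a-octahydronaphthalen-1-ol, via alkyllithium 15 (not isolated), via alkylcerium dichloride 16 (not isolated)
Conditions: 14, t-BuLi (2.0 equiv), Et2O, −78 °C; anhydrous CeCl3, THF, −78 °C; then 9, −78 → 0 °C; aq. NH4Cl
Reagents that add atoms: none
Why: Iodine–lithium exchange and transmetalation give a weakly basic organocerium that should add 1,2 to the hindered C9 carbonyl instead of removing a γ-hydrogen at C6 (organocerium carbonyl addition); attack is expected anti to the C10 methyl, but the new carbinol centre is erased in step 10.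

**Step 10**
Reactants: 17 tertiary allylic alcohol
Product: 18 (5S,10S,13S)-15-[(tert-butyldimethylsilyl)oxy]labd-8-en-7-one
Conditions: [C5H5NH][CrO3Cl] (pyridinium chlorochromate, 3 equiv), 4 Å molecular sieves, CH2Cl2, rt
Reagents that add atoms: pyridinium chlorochromate, [O-][Cr](=O)(=O)Cl.c1cc[nH+]cc1
Why: The tertiary chromate ester undergoes a [3,3]-shift to the C7 chromate, which is oxidised to the tetrasubstituted enone (Babler–Dauben oxidative transposition); the C7 oxygen comes from the chromate.

**Step 11**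
Reactants: 18 (5S,10S,13S)-15-[(tert-butyldimethylsilyl)oxy]labd-8-en-7-one
Product: 20 (5S,9R,10S,13S)-15-[(tert-butyldimethylsilyl)oxy]labd-7-en-7-yl trifluoromethanesulfonate (9α-H), via C7 lithium enolate 19 (not isolated)
Conditions: Li (2.5 equiv), NH3(l)–THF, t-BuOH (1 equiv), −78 °C; isoprene; NH3 evaporated; then PhN(SO2CF3)2, THF, 0 °C → rt
Reagents that add atoms: N-phenylbis(trifluoromethanesulfonyl)imide, FC(F)(F)S(=O)(=O)N(c1ccccc1)S(=O)(=O)C(F)(F)F
Why: Dissolving-metal enone reduction protonates the β-carbon C9 axially on the α-face, anti to the C10 methyl, which sets 9α-H with the chain equatorial and leaves the C7–C8 lithium enolate regiospecifically; O-sulfonylation fixes it as the enol triflate (reductive enolate trapping).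

**Step 12**
Reactants: 20 enol triflate
Product: 21 (5S,9S,10S,13S)-15-[(tert-butyldimethylsilyl)oxy]labd-7-ene
Conditions: Pd(OAc)2 (5 mol %), PPh3 (10 mol %), HCO2H, n-Bu3N, DMF, 60 °C
Reagents that add atoms: none
Why: Palladium-catalysed formate reduction of the vinyl triflate replaces the C7 oxygen by hydrogen without moving the C7=C8 bond or touching C9.

**Step 13**
Reactants: 21 labd-7-ene silyl ether
Product: 22 (13S)-15-[(tert-butyldimethylsilyl)oxy]-7α,8α-epoxylabdane
Conditions: m-CPBA, NaHCO3, CH2Cl2, 0 °C
Reagents that add atoms: 3-chloroperoxybenzoic acid, O=C(OO)c1cccc(Cl)c1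
Why: Peracid epoxidation (Prilezhaev reaction) of the only alkene should occur on the α-face, opposite the axial C10 methyl and the β-oriented C9 chain, which places the C7 oxygen α.

**Step 14**
Reactants: 22 7α,8α-epoxide
Product: 23 (13S)-15-[(tert-butyldimethylsilyl)oxy]labd-8(17)-en-7α-ol
Conditions: Al(OiPr)3 (2 equiv), toluene, reflux
Reagents that add atoms: none
Why: The aluminium alkoxide coordinates the epoxide oxygen and removes a proton from the unhindered C17 methyl in a cyclic syn-elimination (epoxide to allylic alcohol isomerisation), so C8–O breaks toward the exocyclic alkene while the C7–O bond keeps its α-configuration.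

**Step 15**
Reactants: 23 allylic alcohol
Product: 24 (13S)-7α-acetoxy-15-[(tert-butyldimethylsilyl)oxy]labd-8(17)-ene
Conditions: Ac2O, pyridine, DMAP (cat.), CH2Cl2, rt
Reagents that add atoms: acetic anhydride, CC(=O)OC(C)=O
Why: DMAP-catalysed acylation of the axial secondary allylic alcohol proceeds with retention at C7.

**Step 16**
Reactants: 24 acetate silyl ether
Product: 25 (13S)-7α-acetoxylabd-8(17)-en-15-ol
Conditions: HF·pyridine, pyridine–THF, 0 °C → rt
Reagents that add atoms: none
Why: Buffered fluoride desilylation frees the primary alcohol and spares the allylic acetate and the exocyclic alkene.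

**Step 17**
Reactants: 25 acetoxy alcohol
Product: 26 (13S)-7α-acetoxylabd-8(17)-en-15-oic acid
Conditions: TEMPO (cat.), PhI(OAc)2 (2.2 equiv), MeCN–H2O, rt
Reagents that add atoms: water, O
Why: Oxoammonium-mediated oxidation takes the primary alcohol through the aldehyde hydrate to the acid and is compatible with the 1,1-disubstituted alkene and the acetate.

**Step 18**
Reactants: 26 acid
Product: 27 methyl (5S,7R,9R,10S,13S)-7-acetoxylabd-8(17)-en-15-oate (target)
Conditions: Me3SiCHN2, MeOH–toluene, 0 °C
Reagents that add atoms: trimethylsilyldiazomethane, C[Si](C)(C)C=[N+]=[N-]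
Why: O-Methylation of the carboxylic acid by the diazoalkane is neutral and leaves the acetate in place.

**Compound list**
1 | 2,6-dimethyl-1,4-benzoquinone | CC1=CC(=O)C=C(C)C1=O | starting material
2 | 4-methylpenta-1,3-diene | C=CC=C(C)C | starting material
3 | cis-fused cycloadduct, (4aR,8aS)-2,5,5,8a-tetramethyl-4a,5,8,8a-tetrahydronaphthalene-1,4-dione | O=C1C(C)=CC(=O)[C@@H]2C(C)(C)C=CC[C@]12C | intermediate (not isolated)
4 | trans-fused enedione, (4aS,8aS)-2,5,5,8a-tetramethyl-4a,5,8,8a-tetrahydronaphthalene-1,4-dione | O=C1C(C)=CC(=O)[C@H]2C(C)(C)C=CC[C@]12C | intermediate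
5 | (4aS,8aS)-2,5,5,8a-tetramethyloctahydronaphthalene-1,4-dione, C2 epimers | CC1CC(=O)[C@H]2C(C)(C)CCC[C@]2(C)C1=O | intermediate
6 | C6 lithium enolate of 5 (enolate double bond C6=C7) | CC1C=C(O[Li])[C@H]2C(C)(C)CCC[C@]2(C)C1=O | intermediate (not isolated)
7 | (4aS,8aS)-3,4a,8,8-tetramethyl-4-oxo-3,4,4a,5,6,7,8,8a-octahydronaphthalen-1-yl trifluoromethanesulfonate, C3 epimers | CC1C=C(OS(=O)(=O)C(F)(F)F)[C@H]2C(C)(C)CCC[C@]2(C)C1=O | intermediate
8 | deconjugated enone, (4aS,8aS)-2,5,5,8a-tetramethyl-4a,5,6,7,8,8a-hexahydronaphthalen-1(2H)-one, C2 epimers | CC1C=C[C@H]2C(C)(C)CCC[C@]2(C)C1=O | intermediate (not isolated)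
9 | (4aS,8aS)-2,5,5,8a-tetramethyl-4a,5,6,7,8,8a-hexahydronaphthalen-1(4H)-one | CC1=CC[C@H]2C(C)(C)CCC[C@]2(C)C1=O | intermediate
10 | methyl (R)-3-methylglutarate, (3R)-5-methoxy-3-methyl-5-oxopentanoic acid | COC(=O)C[C@H](C)CC(=O)O | starting material
11 | methyl (3R)-5-hydroxy-3-methylpentanoate | COC(=O)C[C@H](C)CCO | intermediate
12 | methyl (3R)-5-[(tert-butyldimethylsilyl)oxy]-3-methylpentanoate | COC(=O)C[C@H](C)CCO[Si](C)(C)C(C)(C)C | intermediate
13 | (3S)-5-[(tert-butyldimethylsilyl)oxy]-3-methylpentan-1-ol | OCC[C@H](C)CCO[Si](C)(C)C(C)(C)C | intermediate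
14 | tert-butyl{[(3R)-5-iodo-3-methylpentyl]oxy}dimethylsilane | ICC[C@H](C)CCO[Si](C)(C)C(C)(C)C | intermediate
15 | alkyllithium from 14, 5-(silyloxy)-3-methylpentyllithium | [Li]CC[C@H](C)CCO[Si](C)(C)C(C)(C)C | intermediate (not isolated)
16 | alkylcerium dichloride from 15 | Cl[Ce](Cl)CC[C@H](C)CCO[Si](C)(C)C(C)(C)C | intermediate (not isolated)
17 | tertiary allylic alcohol, (1S,4aS,8aS)-1-[(3S)-5-{[tert-butyl(dimethyl)silyl]oxy}-3-methylpentyl]-2,5,5,8a-tetramethyl-1,4,4a,5,6,7,8,8a-octahydronaphthalen-1-ol (9β-OH, chain α; either C9 epimer serves) | CC1=CC[C@H]2C(C)(C)CCC[C@]2(C)[C@]1(O)CC[C@H](C)CCO[Si](C)(C)C(C)(C)C | intermediate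
18 | (5S,10S,13S)-15-[(tert-butyldimethylsilyl)oxy]labd-8-en-7-one | CC1=C(CC[C@H](C)CCO[Si](C)(C)C(C)(C)C)[C@@]2(C)CCCC(C)(C)[C@@H]2CC1=O | intermediate
19 | C7 lithium enolate (C7=C8, 9α-H) | CC1=C(O[Li])C[C@H]2C(C)(C)CCC[C@]2(C)[C@H]1CC[C@H](C)CCO[Si](C)(C)C(C)(C)C | intermediate (not isolated)
20 | (5S,9R,10S,13S)-15-[(tert-butyldimethylsilyl)oxy]labd-7-en-7-yl trifluoromethanesulfonate | CC1=C(OS(=O)(=O)C(F)(F)F)C[C@H]2C(C)(C)CCC[C@]2(C)[C@H]1CC[C@H](C)CCO[Si](C)(C)C(C)(C)C | intermediate
21 | (5S,9S,10S,13S)-15-[(tert-butyldimethylsilyl)oxy]labd-7-ene | CC1=CC[C@H]2C(C)(C)CCC[C@]2(C)[C@H]1CC[C@H](C)CCO[Si](C)(C)C(C)(C)C | intermediate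
22 | (13S)-15-[(tert-butyldimethylsilyl)oxy]-7α,8α-epoxylabdane | C[C@@]12O[C@@H]1C[C@H]3C(C)(C)CCC[C@]3(C)[C@H]2CC[C@H](C)CCO[Si](C)(C)C(C)(C)C | intermediate
23 | (13S)-15-[(tert-butyldimethylsilyl)oxy]labd-8(17)-en-7α-ol | C=C1[C@H](O)C[C@H]2C(C)(C)CCC[C@]2(C)[C@H]1CC[C@H](C)CCO[Si](C)(C)C(C)(C)C | intermediate
24 | (13S)-7α-acetoxy-15-[(tert-butyldimethylsilyl)oxy]labd-8(17)-ene | C=C1[C@H](OC(C)=O)C[C@H]2C(C)(C)CCC[C@]2(C)[C@H]1CC[C@H](C)CCO[Si](C)(C)C(C)(C)C | intermediate
25 | (13S)-7α-acetoxylabd-8(17)-en-15-ol | C=C1[C@H](OC(C)=O)C[C@H]2C(C)(C)CCC[C@]2(C)[C@H]1CC[C@H](C)CCO | intermediate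
26 | (13S)-7α-acetoxylabd-8(17)-en-15-oic acid | C=C1[C@H](OC(C)=O)C[C@H]2C(C)(C)CCC[C@]2(C)[C@H]1CC[C@H](C)CC(=O)O | intermediate
27 | methyl (5S,7R,9R,10S,13S)-7-acetoxylabd-8(17)-en-15-oate | C=C1[C@H](OC(C)=O)C[C@H]2C(C)(C)CCC[C@]2(C)[C@H]1CC[C@H](C)CC(=O)OC | target

**Step count**
Total: 18 steps. Longest linear sequence: 14 steps (steps 1–4 and 9–18; the chain branch, steps 5–8 and 9–18, is equally long).

**Steps most likely to fail**

Step 1. The diene may oligomerise under the cationic catalyst faster than it reaches the s-cis geometry, the facial bias may erode at the temperature the slow addition needs, or the ring fusion may not equilibrate fully. Incomplete equilibration can be finished on dione 5, where H-5 is still α to the C6 carbonyl. The fallback gives up catalyst control in favour of resolution; it sets out from compounds 1 and 2 and comes back at compound 4. The cycloaddition is run without a chiral catalyst, either thermally at about 12 kbar or with SnCl4, and alumina equilibration gives the racemic trans-fused enedione F1. Luche reduction (NaBH4, CeCl3·7H2O, MeOH, −78 °C) of the less hindered C6 carbonyl gives the racemic 6β-allylic alcohol F2. Acylation with (1S)-camphanoyl chloride (Et3N, DMAP) gives two diastereomeric esters that are separated by crystallisation or chromatography: the camphanate of the (4R,4aS,8aS)-alcohol F3 is kept and the diastereomeric camphanate F4 is set aside. Methanolysis (K2CO3, MeOH) frees the enantiopure allylic alcohol F5, and oxidation with Dess–Martin periodinane returns compound 4.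

Step 11. The C7 carbonyl may be over-reduced, or the hindered tetrasubstituted lithium enolate may take up a proton instead of the sulfonyl group, giving the saturated ketone. The fallback replaces the enolate chemistry by a reductive 1,3-transposition of an allylic alcohol; it sets out from compound 18 and comes back at compound 21. Reduction with i-Bu2AlH (CH2Cl2, −78 °C), hydride arriving on the α-face, gives the 7β-allylic alcohol F8. Mitsunobu displacement with 2-nitrobenzenesulfonylhydrazide (PPh3, diethyl azodicarboxylate, THF, −30 °C) proceeds with inversion to the 7α-sulfonylhydrazide F9. On warming this loses the sulfinic acid to give the allylic diazene F10, whose retro-ene loss of N2 delivers hydrogen to C9 on the α-face and moves the double bond to C7=C8, giving 21.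

Step 3. Proton transfer between enolate sites before trapping, or direct deprotonation at C8 or C5, would give regioisomeric triflates. The fallback removes the C6 carbonyl as a hydrazone and reintroduces the alkene afterwards; it sets out from compound 5 and comes back at compound 9. 4-Methylbenzenesulfonylhydrazide condenses at the C6 carbonyl (the C9 carbonyl is flanked by quaternary C10 and methyl-bearing C8) to give the mono-tosylhydrazone F6. Catecholborane followed by NaOAc·3H2O reduces it to the C6-methylene ketone F7. Dehydrogenation with 2-iodoxybenzoic acid (DMSO, 70 °C), possible only toward C7–C8, gives enone 9.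

**Further compounds**
F1 | step 1 | racemic trans-fused enedione (4 and its enantiomer) | O=C1C(C)=CC(=O)[C@H]2C(C)(C)C=CC[C@]12C.O=C1C(C)=CC(=O)[C@@H]2C(C)(C)C=CC[C@@]12C
F2 | step 1 | racemic 6β-allylic alcohol, 4-hydroxy-2,5,5,8a-tetramethyl-4a,5,8,8a-tetrahydronaphthalen-1(4H)-one (both enantiomers) | CC1=C[C@@H](O)[C@H]2C(C)(C)C=CC[C@]2(C)C1=O.CC1=C[C@H](O)[C@@H]2C(C)(C)C=CC[C@@]2(C)C1=O
F3 | step 1 | (1S)-camphanate of the (4R,4aS,8aS)-alcohol | CC1=C[C@@H](OC(=O)[C@@]34CC[C@@](C)(C(=O)O3)C4(C)C)[C@H]2C(C)(C)C=CC[C@]2(C)C1=O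
F4 | step 1 | (1S)-camphanate of the (4S,4aR,8aR)-alcohol | CC1=C[C@H](OC(=O)[C@@]34CC[C@@](C)(C(=O)O3)C4(C)C)[C@@H]2C(C)(C)C=CC[C@@]2(C)C1=O
F5 | step 1 | (4R,4aS,8aS)-4-hydroxy-2,5,5,8a-tetramethyl-4a,5,8,8a-tetrahydronaphthalen-1(4H)-one | CC1=C[C@@H](O)[C@H]2C(C)(C)C=CC[C@]2(C)C1=O
F6 | step 3 | C6 mono-tosylhydrazone of 5 | CC1CC(=NNS(=O)(=O)c3ccc(C)cc3)[C@H]2C(C)(C)CCC[C@]2(C)C1=O
F7 | step 3 | (4aS,8aS)-2,5,5,8a-tetramethyloctahydronaphthalen-1(2H)-one, C2 epimers | CC1CC[C@H]2C(C)(C)CCC[C@]2(C)C1=O
F8 | step 11 | (13S)-15-[(tert-butyldimethylsilyl)oxy]labd-8-en-7β-ol | CC1=C(CC[C@H](C)CCO[Si](C)(C)C(C)(C)C)[C@@]2(C)CCCC(C)(C)[C@@H]2C[C@@H]1O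
F9 | step 11 | 7α-[1-(2-nitrophenylsulfonyl)hydrazin-1-yl]labd-8-ene 15-silyl ether | CC1=C(CC[C@H](C)CCO[Si](C)(C)C(C)(C)C)[C@@]2(C)CCCC(C)(C)[C@@H]2C[C@H]1N(N)S(=O)(=O)c3ccccc3[N+](=O)[O-]
F10 | step 11 | 7α-diazenyllabd-8-ene 15-silyl ether | CC1=C(CC[C@H](C)CCO[Si](C)(C)C(C)(C)C)[C@@]2(C)CCCC(C)(C)[C@@H]2C[C@H]1N=N
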